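In a closed flask the target and everything else together make up the charge, and on the plain assumption that the rest of the charge goes on to target I reckoned on one quantity, the pace (an apparent first-order constant): the natural logarithm of the reciprocal of the non-target share, divided by the hours run.

| flask | substrate | remark | time |
|---|---|---|---|
| zeta | 0.80 M | run made earlier |  |
| alpha | 0.40 M | run made earlier |  |
| epsilon | 1.6 M | run made earlier |  |
| Saturday's | 0.80 M | everything together in a closed stirred flask, run for 50 h | 50 h |
| Thursday's | 0.80 M | one stirred flow tank at steady state, fed with the mixture as stated, mean residence time 50 h |  |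
| Tuesday's | 0.80 M | one stirred flow tank at steady state, fed with the mixture as stated, mean residence time 150 h |  |

| zeta: time / h | zeta: target / % | alpha: time / h | alpha: target / % | epsilon: time / h | epsilon: target / % |
|---|---|---|---|---|---|
| 6.00 | 1 | 5.00 | 2 | 12.0 | 3 |
| 12.0 | 1 | 15.0 | 8 | 25.0 | 5 |
| 20.0 | 9 | 30.0 | 15 | 40.0 | 16 |
| 25.0 | 14 | 40.0 | 23 | 50.0 | 14 |
| 30.0 | 13 | 60.0 | 32 | 60.0 | 19 |

(standard deviation of a reading: 2 percentage points)

- the stated concentrations are those of everything mixed, before any reaction; amounts are the same in each set-up
- what was read earlier has a scatter of 2 percentage points, one standard deviation
- the earlier runs were made in a closed, stirred flask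

- the set-up with the highest amount of target at the outlet or at the end, in percent of the substrate put in ("none" if the first two lie within 2 percentage points) (Saturday's / Thursday's / Tuesday's / none)
- amount of target at the outlet or at the end, in percent of the substrate put in, Saturday's
- amount of target at the outlet or at the end, in percent of the substrate put in, Thursday's
- amount of target at the outlet or at the end, in percent of the substrate put in, Tuesday's

The last reading of the alpha run gave a pace of 0.00643 h⁻¹ and the last of the epsilon run 0.00351 h⁻¹, so the alpha run's pace was faster than the epsilon run's. The alpha charge is half of Saturday's and the epsilon charge twice it, so I took the geometric mean of the two, 0.00475 h⁻¹, as the pace at this charge. Over 50 h in the closed flask that gave 21.1% of the charge as target. The second way used the zeta run, which has Saturday's charge and played no part in the first: its 13% at 30.0 h means a pace of 0.00464 h⁻¹, and so 20.7%. These come from different flasks and differ by 0.40 percentage points, less than the scatter of 2 points, so I carried the pace on to the tanks.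

For a stirred tank at steady state I kept the same assumption, with the target leaving balanced by the pace acting on the non-target share, which makes the target share the pace times the residence time, over one plus that product. Thursday's came to 19.2%, less than the closed flask, and Tuesday's to 41.6%, more than either.

The forecast read the same runs otherwise, “That points to saturation kinetics, not first order.” It gave Saturday's 22%, Thursday's 20% and Tuesday's 46%, with Tuesday's best. On Tuesday's it stood higher than my figure by 4.4 points.

The flasks gave 22.9% for Saturday's, 20.5% for Thursday's and 39.3% for Tuesday's, so Tuesday's came first, with my figure for that tank 2.3 points high and the forecast 6.7 points high.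

    substrate ⇌ side product (K = 0.490, k = 0.0350 h⁻¹)
    substrate ⇌ intermediate A (K = 0.180, k = 0.0280 h⁻¹)
    substrate ⇌ intermediate B (K = 1.80, k = 0.0330 h⁻¹)
    intermediate B → intermediate C (k = 0.00960 h⁻¹)
    intermediate B → target (k = 0.0450 h⁻¹)
    intermediate C ⇌ intermediate D (K = 1.20, k = 0.0790 h⁻¹)
    2 substrate → homo dimer (k = 0.0500 L mol⁻¹ h⁻¹)

At its end Saturday's flask held homo dimer at 41.3% beside target at 22.9%. Put once more to Saturday's flask, now left until 500 h, the pace gave 90.7%, and the flask held target at 44.9% beside homo dimer at 45.5%.

The runs were computed with constants of no real substance, noise included.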